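**Retrosynthetic overview**

1. The acrylic acid is unveiled last by oxidation of a silyl-protected allylic CH2OH on ring C2. The C1'–C2' bond comes from alkylation of a lithiated (E)-allyl sulfone (tail) with a ring-CH2I electrophile (head), followed by Pd/hydride desulfonylation.
2. The tail is made from geranyl acetate, cut at C6=C7 to the aldehyde, and the alkenyl triflate of 6-methylhept-5-en-2-one. They are joined by Nozaki–Hiyama–Kishi coupling, and oxidation then CBS reduction sets (R)-C7'.
3. The structural feature the route rests on is ring C5 of the oxane (O1, C2–C6). It carries H and two CH2 groups, ring C6 (bound to O1) and chain C1', so it can be hidden as the prochiral C3 of a 3-substituted oxetane.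
4. The oxane is the only ring and is formed once, in step 8. The C2 hydroxyl opens the oxetane at one CH2 (bond O1–C6), the other arm becomes C1'–OH, and the C2 centre relays its configuration to C5.
5. The oxetane precursor comes from oxetan-3-one (Wittig, hydrogenation, oxidation), Nozaki–Hiyama–Kishi coupling with silylated 2-bromoallyl alcohol, oxidation and CBS reduction ((R)-C2).

Key step: step 8

Assumption: the (R) antipode of the phosphoric acid is taken as the one matched to the (R)-carbinol; if a test of both antipodes shows the reverse, the (S) acid is used with no other change.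

**Route**

Step 1
Reactants: 1 oxetan-3-one; 2 (3-benzyloxypropyl)triphenylphosphonium bromide
Product: 4 3-[3-(benzyloxy)propylidene]oxetane, via phosphorus ylide 3 (not isolated)
Conditions: NaN(SiMe3)2, THF, 0 °C; then 1, −78 °C → rt
Reagents that add atoms: none
Why: Wittig olefination of an unhindered, electrophilic ketone by a non-stabilised ylide; the alkene geometry is irrelevant because the alkene is saturated in step 2.

Step 2
Reactants: 4 3-[3-(benzyloxy)propylidene]oxetane
Product: 5 3-(oxetan-3-yl)propan-1-ol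
Conditions: H2 (1 atm), 10% Pd/C, EtOH, rt
Reagents that add atoms: none
Why: Heterogeneous hydrogenation should saturate the strained exocyclic alkene and hydrogenolyse the benzyl ether in the same operation, the oxetane being inert to Pd/C under neutral conditions.

Step 3
Reactants: 5 3-(oxetan-3-yl)propan-1-ol
Product: 6 3-(oxetan-3-yl)propanal
Conditions: TEMPO (10 mol %), PhI(OAc)2, CH2Cl2, rt
Reagents that add atoms: none
Why: Oxoammonium (TEMPO) oxidation of a primary alcohol stops at the aldehyde under non-aqueous, nearly neutral conditions that should leave the oxetane intact.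

Step 4
Reactants: 7 2-bromoprop-2-en-1-ol
Product: 8 [(2-bromoprop-2-en-1-yl)oxy](tert-butyl)dimethylsilane
Conditions: TBSCl, imidazole, CH2Cl2, 0 °C → rt
Reagents that add atoms: tert-butyldimethylsilyl chloride, CC(C)(C)[Si](C)(C)Cl
Why: Imidazole-promoted silylation of a primary alcohol.

Step 5
Reactants: 6 3-(oxetan-3-yl)propanal; 8 [(2-bromoprop-2-en-1-yl)oxy](tert-butyl)dimethylsilane
Product: 10 rac-2-{[(tert-butyldimethylsilyl)oxy]methyl}-5-(oxetan-3-yl)pent-1-en-3-ol, via alkenylchromium dichloride 9 (not isolated)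
Conditions: CrCl2 (excess), NiCl2 (cat.), DMF, rt
Reagents that add atoms: none
Why: Nozaki–Hiyama–Kishi coupling: zerovalent nickel inserts into the C–Br bond, the alkenyl group passes to trivalent chromium and the alkenylchromium adds only to the aldehyde, giving the racemic carbinol that steps 6 and 7 correct.

Step 6
Reactants: 10 rac-2-{[(tert-butyldimethylsilyl)oxy]methyl}-5-(oxetan-3-yl)pent-1-en-3-ol
Product: 11 2-{[(tert-butyldimethylsilyl)oxy]methyl}-5-(oxetan-3-yl)pent-1-en-3-one
Conditions: Dess–Martin periodinane, CH2Cl2, 0 °C → rt; used at once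
Reagents that add atoms: none
Why: Dess–Martin oxidation of a secondary allylic alcohol under mild non-basic conditions should give the α-methylene ketone without touching the oxetane or silyl ether.

Step 7
Reactants: 11 2-{[(tert-butyldimethylsilyl)oxy]methyl}-5-(oxetan-3-yl)pent-1-en-3-one
Product: 12 (3R)-2-{[(tert-butyldimethylsilyl)oxy]methyl}-5-(oxetan-3-yl)pent-1-en-3-ol
Conditions: (S)-2-methyl-CBS-oxazaborolidine (20 mol %), catecholborane, toluene, −78 °C; then MeOH, aq. NaOH
Reagents that add atoms: none
Why: Corey–Bakshi–Shibata reduction in which the branched alkenyl group is the large substituent and the CH2CH2 chain the small one, so the (S)-catalyst should deliver hydride to give the (R)-carbinol, catecholborane at low temperature avoiding hydroboration.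

Step 8
Reactants: 12 (3R)-2-{[(tert-butyldimethylsilyl)oxy]methyl}-5-(oxetan-3-yl)pent-1-en-3-ol
Product: 13 [(3R,6R)-6-{3-[(tert-butyldimethylsilyl)oxy]prop-1-en-2-yl}oxan-3-yl]methanol
Conditions: (R)-3,3'-bis(2,4,6-triisopropylphenyl)-1,1'-binaphthyl-2,2'-diyl hydrogen phosphate (10 mol %), toluene (0.02 M), 4 Å MS, rt → 40 °C
Reagents that add atoms: none
Why: The phosphoric acid hydrogen-bonds to the oxetane oxygen and, through its phosphoryl oxygen, to the carbinol hydroxyl (the future O1 on ring C2), which then attacks one oxetane CH2 from the back in an SN2 displacement driven by release of the four-ring strain; the closest known reaction type is the chiral-phosphoric-acid-catalysed intramolecular desymmetrising opening of 3-substituted oxetanes by a tethered hydroxyl to give six-membered cyclic ethers. The oxane closes in the 6-exo-tet mode by forming O1–C6, and the other arm is left as the C1' hydroxymethyl group. Since the departing oxygen stays bonded to the second oxetane CH2, the four-membered ring holds that carbon antiperiplanar to the incoming oxygen about C5–C6, which places it equatorial on the chair-like transition state whichever CH2 is attacked. The two diastereotopic CH2 groups therefore differ only in whether the C2 alkenyl substituent is equatorial or axial, and the equatorial arrangement leads to the 2,5-trans ring, so the new C5 centre is set by the C2 carbinol centre from step 7 and reinforced by the matched acid antipode. The selectivity the step needs is this choice between the two CH2 groups, together with intramolecular over intermolecular opening, which dilution secures; the C2–O bond is never broken, so C2 keeps its configuration.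

Step 9
Reactants: 13 [(3R,6R)-6-{3-[(tert-butyldimethylsilyl)oxy]prop-1-en-2-yl}oxan-3-yl]methanol
Product: 14 tert-butyl({2-[(2R,5S)-5-(iodomethyl)oxan-2-yl]prop-2-en-1-yl}oxy)dimethylsilane
Conditions: I2, PPh3, imidazole, CH2Cl2, 0 °C → rt
Reagents that add atoms: iodine, II
Why: Garegg–Samuelsson (Appel-type) iodination, an SN2 displacement of the alkoxyphosphonium group by iodide at the primary carbon that touches no stereocentre.

Step 10
Reactants: 15 geranyl acetate
Product: 16 (2E)-5-(3,3-dimethyloxiran-2-yl)-3-methylpent-2-en-1-yl acetate (racemic)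
Conditions: mCPBA (1.0 equiv), CH2Cl2, −20 → 0 °C
Reagents that add atoms: 3-chloroperoxybenzoic acid, OOC(=O)c1cccc(Cl)c1
Why: Prilezhaev epoxidation should select the electron-rich remote trisubstituted alkene, the 2,3-alkene being deactivated by the allylic acetate; the epoxide configuration is lost in step 11.

Step 11
Reactants: 16 (2E)-5-(3,3-dimethyloxiran-2-yl)-3-methylpent-2-en-1-yl acetate
Product: 18 (2E)-3-methyl-6-oxohex-2-en-1-yl acetate, via diol 17 (not isolated)
Conditions: HIO4·2H2O, THF/H2O, 0 °C
Reagents that add atoms: none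
Why: Acid-catalysed opening of the epoxide by water at its tertiary carbon gives the vicinal diol, which periodic acid cleaves (Malaprade reaction) to the aldehyde and acetone, the water oxygen leaving in the acetone and the (E)-alkene and acetate staying untouched.

Step 12
Reactants: 19 6-methylhept-5-en-2-one
Product: 21 6-methylhepta-1,5-dien-2-yl trifluoromethanesulfonate, via lithium enolate 20 (not isolated)
Conditions: LiN(iPr)2 (commercial solution), THF, −78 °C; then PhNTf2, −78 → 0 °C
Reagents that add atoms: N-phenylbis(trifluoromethanesulfonimide), O=S(=O)(N(c1ccccc1)S(=O)(=O)C(F)(F)F)C(F)(F)F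
Why: Kinetic deprotonation of the methyl ketone at its methyl group by the hindered amide and O-triflation of the terminal enolate.

Step 13
Reactants: 18 (2E)-3-methyl-6-oxohex-2-en-1-yl acetate; 21 6-methylhepta-1,5-dien-2-yl trifluoromethanesulfonate
Product: 23 rac-(2E)-6-hydroxy-3,11-dimethyl-7-methylidenedodeca-2,10-dien-1-yl acetate, via alkenylchromium dichloride 22 (not isolated)
Conditions: CrCl2 (excess), NiCl2 (cat.), DMF, rt
Reagents that add atoms: none
Why: Nozaki–Hiyama–Kishi coupling of an alkenyl triflate, whose alkenylchromium adds to the aldehyde and tolerates the allylic acetate; the racemic carbinol is corrected in steps 14 and 15.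

Step 14
Reactants: 23 rac-(2E)-6-hydroxy-3,11-dimethyl-7-methylidenedodeca-2,10-dien-1-yl acetate
Product: 24 (2E)-3,11-dimethyl-7-methylidene-6-oxododeca-2,10-dien-1-yl acetate
Conditions: Dess–Martin periodinane, CH2Cl2, 0 °C → rt; used at once
Reagents that add atoms: none
Why: Dess–Martin oxidation of the secondary allylic alcohol to the α-methylene ketone.

Step 15
Reactants: 24 (2E)-3,11-dimethyl-7-methylidene-6-oxododeca-2,10-dien-1-yl acetate
Product: 25 (2E,6R)-6-hydroxy-3,11-dimethyl-7-methylidenedodeca-2,10-dien-1-yl acetate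
Conditions: (S)-2-methyl-CBS-oxazaborolidine (20 mol %), catecholborane, toluene, −78 °C; then MeOH, aq. NaHCO3
Reagents that add atoms: none
Why: Corey–Bakshi–Shibata reduction with the 1,1-disubstituted alkenyl group as the large substituent, so the (S)-catalyst should give the (R)-carbinol (C7' of the target), the acetate being inert to catecholborane.

Step 16
Reactants: 25 (2E,6R)-6-hydroxy-3,11-dimethyl-7-methylidenedodeca-2,10-dien-1-yl acetate
Product: 26 (2E,6R)-3,11-dimethyl-7-methylidene-6-[(triisopropylsilyl)oxy]dodeca-2,10-dien-1-yl acetate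
Conditions: TIPSOTf, 2,6-lutidine, CH2Cl2, −78 → 0 °C
Reagents that add atoms: triisopropylsilyl trifluoromethanesulfonate, CC(C)[Si](C(C)C)(C(C)C)OS(=O)(=O)C(F)(F)F
Why: Silylation of the hindered secondary alcohol by the reactive silyl triflate gives an ether robust enough to outlast the primary TBS ether in step 20.

Step 17
Reactants: 26 (2E,6R)-3,11-dimethyl-7-methylidene-6-[(triisopropylsilyl)oxy]dodeca-2,10-dien-1-yl acetate
Product: 27 {[(2E,6R)-3,11-dimethyl-7-methylidene-1-(phenylsulfonyl)dodeca-2,10-dien-6-yl]oxy}triisopropylsilane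
Conditions: PhSO2Na, Pd(PPh3)4 (5 mol %), THF/MeOH, rt
Reagents that add atoms: sodium benzenesulfinate, [Na+].[O-]S(=O)c1ccccc1
Why: Tsuji–Trost allylic substitution in which zerovalent palladium ionises the primary allylic acetate and the sulfinate attacks the unsubstituted terminus through sulfur, the (E) geometry being kept because syn–anti exchange would need a σ-bond at the fully substituted terminus.

Step 18
Reactants: 27 {[(2E,6R)-3,11-dimethyl-7-methylidene-1-(phenylsulfonyl)dodeca-2,10-dien-6-yl]oxy}triisopropylsilane; 14 tert-butyl({2-[(2R,5S)-5-(iodomethyl)oxan-2-yl]prop-2-en-1-yl}oxy)dimethylsilane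
Product: 29 tert-butyldimethyl({2-[(2R,5R)-5-[(3E,7R)-4,12-dimethyl-8-methylidene-2-(phenylsulfonyl)-7-(triisopropylsilyloxy)trideca-3,11-dien-1-yl]oxan-2-yl]prop-2-en-1-yl}oxy)silane, via lithiated sulfone 28 (not isolated)
Conditions: n-BuLi, THF, −78 °C; HMPA; then 14, −78 → −20 °C
Reagents that add atoms: none
Why: α-Alkylation of a lithiated allylic sulfone (Julia-type coupling) by SN2 at the primary iodide, the carbanion reacting at the sulfonyl carbon and the (E)-alkene staying in place; the new sulfonyl-bearing centre forms as both epimers and is erased in step 19.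

Step 19
Reactants: 29 coupled sulfone (as named in step 18)
Product: 30 tert-butyl({2-[(2R,5S)-5-[(3E,7R)-4,12-dimethyl-8-methylidene-7-(triisopropylsilyloxy)trideca-3,11-dien-1-yl]oxan-2-yl]prop-2-en-1-yl}oxy)dimethylsilane
Conditions: PdCl2(dppp) (10 mol %), LiBHEt3, THF, 0 °C → rt
Reagents that add atoms: none
Why: Palladium-catalysed reductive desulfonylation of an allylic sulfone, in which hydride is delivered to the less substituted terminus of the π-allyl complex so that the trisubstituted alkene should keep its position and (E) geometry.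

Step 20
Reactants: 30 bis-silyl ether (as named in step 19)
Product: 31 2-[(2R,5S)-5-[(3E,7R)-4,12-dimethyl-8-methylidene-7-(triisopropylsilyloxy)trideca-3,11-dien-1-yl]oxan-2-yl]prop-2-en-1-ol
Conditions: PPTS, MeOH, rt
Reagents that add atoms: none
Why: Acid-catalysed methanolysis removes the primary TBS ether far faster than the hindered secondary TIPS ether.

Step 21
Reactants: 31 primary allylic alcohol (as named in step 20)
Product: 32 2-[(2R,5S)-5-[(3E,7R)-4,12-dimethyl-8-methylidene-7-(triisopropylsilyloxy)trideca-3,11-dien-1-yl]oxan-2-yl]prop-2-enal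
Conditions: TEMPO (10 mol %), PhI(OAc)2, CH2Cl2, rt; used at once
Reagents that add atoms: none
Why: TEMPO oxidation of a primary allylic alcohol stops at the enal under nearly neutral conditions that should not epimerise ring C2.

Step 22
Reactants: 32 enal (as named in step 21)
Product: 33 2-[(2R,5S)-5-[(3E,7R)-4,12-dimethyl-8-methylidene-7-(triisopropylsilyloxy)trideca-3,11-dien-1-yl]oxan-2-yl]prop-2-enoic acid
Conditions: NaClO2, NaH2PO4, 2-methyl-2-butene, t-BuOH/H2O, 0 °C → rt
Reagents that add atoms: sodium chlorite, [Na+].[O-]Cl=O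
Why: Pinnick oxidation converts the α-substituted enal into the acrylic acid while excess 2-methyl-2-butene takes up the hypochlorous acid that would otherwise attack the alkenes.

Step 23
Reactants: 33 silyl-protected acid (as named in step 22)
Product: 34 2-[(2R,5S)-5-[(3E,7R)-7-hydroxy-4,12-dimethyl-8-methylidenetrideca-3,11-dien-1-yl]oxan-2-yl]prop-2-enoic acid (the target)
Conditions: TBAF (excess), THF, rt → 40 °C; work-up at pH 4
Reagents that add atoms: none
Why: Fluoride cleaves the Si–O bond of the secondary silyl ether, the carboxylate being inert, and mild acidification releases the free acid.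

**Compound list**

1 | oxetan-3-one | O=C1COC1 | starting material
2 | (3-benzyloxypropyl)triphenylphosphonium bromide | [Br-].C(CC[P+](c1ccccc1)(c1ccccc1)c1ccccc1)OCc1ccccc1 | starting material
3 | (3-benzyloxypropylidene)triphenylphosphorane | C(=P(c1ccccc1)(c1ccccc1)c1ccccc1)CCOCc1ccccc1 | intermediate
4 | 3-[3-(benzyloxy)propylidene]oxetane | C(CCOCc1ccccc1)=C1COC1 | intermediate
5 | 3-(oxetan-3-yl)propan-1-ol | OCCCC1COC1 | intermediate
6 | 3-(oxetan-3-yl)propanal | O=CCCC1COC1 | intermediate
7 | 2-bromoprop-2-en-1-ol | C=C(Br)CO | starting material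
8 | [(2-bromoprop-2-en-1-yl)oxy](tert-butyl)dimethylsilane | C=C(Br)CO[Si](C)(C)C(C)(C)C | intermediate
9 | {3-[(tert-butyldimethylsilyl)oxy]prop-1-en-2-yl}chromium dichloride | C=C(CO[Si](C)(C)C(C)(C)C)[Cr](Cl)Cl | intermediate
10 | rac-2-{[(tert-butyldimethylsilyl)oxy]methyl}-5-(oxetan-3-yl)pent-1-en-3-ol | C=C(CO[Si](C)(C)C(C)(C)C)C(O)CCC1COC1 | intermediate
11 | 2-{[(tert-butyldimethylsilyl)oxy]methyl}-5-(oxetan-3-yl)pent-1-en-3-one | C=C(CO[Si](C)(C)C(C)(C)C)C(=O)CCC1COC1 | intermediate
12 | (3R)-2-{[(tert-butyldimethylsilyl)oxy]methyl}-5-(oxetan-3-yl)pent-1-en-3-ol | C=C(CO[Si](C)(C)C(C)(C)C)[C@H](O)CCC1COC1 | intermediate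
13 | [(3R,6R)-6-{3-[(tert-butyldimethylsilyl)oxy]prop-1-en-2-yl}oxan-3-yl]methanol (2,5-trans oxane) | OC[C@H]1CC[C@H](C(=C)CO[Si](C)(C)C(C)(C)C)OC1 | intermediate
14 | tert-butyl({2-[(2R,5S)-5-(iodomethyl)oxan-2-yl]prop-2-en-1-yl}oxy)dimethylsilane | IC[C@H]1CC[C@H](C(=C)CO[Si](C)(C)C(C)(C)C)OC1 | intermediate
15 | geranyl acetate, (2E)-3,7-dimethylocta-2,6-dien-1-yl acetate | CC(C)=CCC/C(C)=C/COC(C)=O | starting material
16 | (2E)-5-(3,3-dimethyloxiran-2-yl)-3-methylpent-2-en-1-yl acetate (racemic) | CC1(C)OC1CC/C(C)=C/COC(C)=O | intermediate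
17 | (2E)-6,7-dihydroxy-3,7-dimethyloct-2-en-1-yl acetate (racemic) | CC(C)(O)C(O)CC/C(C)=C/COC(C)=O | intermediate
18 | (2E)-3-methyl-6-oxohex-2-en-1-yl acetate | O=CCC/C(C)=C/COC(C)=O | intermediate
19 | 6-methylhept-5-en-2-one | CC(=O)CCC=C(C)C | starting material
20 | lithium 6-methylhepta-1,5-dien-2-olate | [Li]OC(=C)CCC=C(C)C | intermediate
21 | 6-methylhepta-1,5-dien-2-yl trifluoromethanesulfonate | C=C(CCC=C(C)C)OS(=O)(=O)C(F)(F)F | intermediate
22 | (6-methylhepta-1,5-dien-2-yl)chromium dichloride | C=C(CCC=C(C)C)[Cr](Cl)Cl | intermediate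
23 | rac-(2E)-6-hydroxy-3,11-dimethyl-7-methylidenedodeca-2,10-dien-1-yl acetate | C=C(CCC=C(C)C)C(O)CC/C(C)=C/COC(C)=O | intermediate
24 | (2E)-3,11-dimethyl-7-methylidene-6-oxododeca-2,10-dien-1-yl acetate | C=C(CCC=C(C)C)C(=O)CC/C(C)=C/COC(C)=O | intermediate
25 | (2E,6R)-6-hydroxy-3,11-dimethyl-7-methylidenedodeca-2,10-dien-1-yl acetate | C=C(CCC=C(C)C)[C@H](O)CC/C(C)=C/COC(C)=O | intermediate
26 | (2E,6R)-3,11-dimethyl-7-methylidene-6-[(triisopropylsilyl)oxy]dodeca-2,10-dien-1-yl acetate | C=C(CCC=C(C)C)[C@H](O[Si](C(C)C)(C(C)C)C(C)C)CC/C(C)=C/COC(C)=O | intermediate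
27 | {[(2E,6R)-3,11-dimethyl-7-methylidene-1-(phenylsulfonyl)dodeca-2,10-dien-6-yl]oxy}triisopropylsilane | C=C(CCC=C(C)C)[C@H](O[Si](C(C)C)(C(C)C)C(C)C)CC/C(C)=C/CS(=O)(=O)c1ccccc1 | intermediate
28 | 27 lithiated at C1, the sulfonyl carbon | C=C(CCC=C(C)C)[C@H](O[Si](C(C)C)(C(C)C)C(C)C)CC/C(C)=C/C([Li])S(=O)(=O)c1ccccc1 | intermediate
29 | tert-butyldimethyl({2-[(2R,5R)-5-[(3E,7R)-4,12-dimethyl-8-methylidene-2-(phenylsulfonyl)-7-(triisopropylsilyloxy)trideca-3,11-dien-1-yl]oxan-2-yl]prop-2-en-1-yl}oxy)silane (both epimers at the sulfonyl carbon; ring 2,5-trans) | C=C(CCC=C(C)C)[C@H](O[Si](C(C)C)(C(C)C)C(C)C)CC/C(C)=C/C(C[C@H]1CC[C@H](C(=C)CO[Si](C)(C)C(C)(C)C)OC1)S(=O)(=O)c1ccccc1 | intermediate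
30 | tert-butyl({2-[(2R,5S)-5-[(3E,7R)-4,12-dimethyl-8-methylidene-7-(triisopropylsilyloxy)trideca-3,11-dien-1-yl]oxan-2-yl]prop-2-en-1-yl}oxy)dimethylsilane | C=C(CCC=C(C)C)[C@H](O[Si](C(C)C)(C(C)C)C(C)C)CC/C(C)=C/CC[C@H]1CC[C@H](C(=C)CO[Si](C)(C)C(C)(C)C)OC1 | intermediate
31 | 2-[(2R,5S)-5-[(3E,7R)-4,12-dimethyl-8-methylidene-7-(triisopropylsilyloxy)trideca-3,11-dien-1-yl]oxan-2-yl]prop-2-en-1-ol | C=C(CCC=C(C)C)[C@H](O[Si](C(C)C)(C(C)C)C(C)C)CC/C(C)=C/CC[C@H]1CC[C@H](C(=C)CO)OC1 | intermediate
32 | 2-[(2R,5S)-5-[(3E,7R)-4,12-dimethyl-8-methylidene-7-(triisopropylsilyloxy)trideca-3,11-dien-1-yl]oxan-2-yl]prop-2-enal | C=C(CCC=C(C)C)[C@H](O[Si](C(C)C)(C(C)C)C(C)C)CC/C(C)=C/CC[C@H]1CC[C@H](C(=C)C=O)OC1 | intermediate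
33 | 2-[(2R,5S)-5-[(3E,7R)-4,12-dimethyl-8-methylidene-7-(triisopropylsilyloxy)trideca-3,11-dien-1-yl]oxan-2-yl]prop-2-enoic acid | C=C(CCC=C(C)C)[C@H](O[Si](C(C)C)(C(C)C)C(C)C)CC/C(C)=C/CC[C@H]1CC[C@H](C(=C)C(=O)O)OC1 | intermediate
34 | 2-[(2R,5S)-5-[(3E,7R)-7-hydroxy-4,12-dimethyl-8-methylidenetrideca-3,11-dien-1-yl]oxan-2-yl]prop-2-enoic acid | C=C(CCC=C(C)C)[C@H](O)CC/C(C)=C/CC[C@H]1CC[C@H](C(=C)C(=O)O)OC1 | target

**Step count**

Total: 23 steps. Longest linear sequence: 14 steps (steps 1–3, 5–9 and 18–23, from oxetan-3-one).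

**Steps most likely to fail, with fallbacks**

Step 8. The two diastereotopic oxetane CH2 groups may not be discriminated well enough if a boat-like closure or a mismatched acid competes, which would erode the 2,5-trans preference. The monosubstituted oxetane may also open slowly enough for intermolecular oligomerisation to take over. The fallback sets out from 12, comes back at 13, and makes the choice of CH2 group a purely catalyst-controlled intermolecular event followed by a stereospecific ring closure. Acetylation of 12 (Ac2O, pyridine, DMAP) would give (3R)-2-{[(tert-butyldimethylsilyl)oxy]methyl}-5-(oxetan-3-yl)pent-1-en-3-yl acetate F1. Enantioselective opening of its oxetane by TMSBr under a chiral squaramide hydrogen-bond-donor catalyst, a known reaction of 3-substituted oxetanes, would give (3R,6R)-7-bromo-2-{[(tert-butyldimethylsilyl)oxy]methyl}-6-[(trimethylsilyloxy)methyl]hept-1-en-3-yl acetate F2, the catalyst antipode being chosen for the (R)-bromomethyl centre. K2CO3 in MeOH would remove the acetate and the trimethylsilyl ether to give (2R,5R)-2-(bromomethyl)-6-{[(tert-butyldimethylsilyl)oxy]methyl}hept-6-ene-1,5-diol F3. NaH in THF would then close the oxane by a Williamson 6-exo-tet displacement of bromide by the secondary alkoxide, giving 13.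

Step 18. SN2 displacement at the β-branched primary iodide may be slow, so that E2 elimination by the basic sulfonyl carbanion and proton transfer compete. The Pd/hydride desulfonylation that follows (step 19) could also shift or isomerise the alkene. The fallback reverses the polarity of the union, sets out from 26 and 14, and comes back at 30, passing over 27 to 29.
- Methanolysis of 26 (K2CO3, MeOH) would give (2E,6R)-3,11-dimethyl-7-methylidene-6-[(triisopropylsilyl)oxy]dodeca-2,10-dien-1-ol F4.
- CBr4 and PPh3 in CH2Cl2 would convert it into {[(2E,6R)-1-bromo-3,11-dimethyl-7-methylidenedodeca-2,10-dien-6-yl]oxy}triisopropylsilane F5, a highly reactive allylic electrophile.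
- Iodide 14 with PhSO2Na in DMF would give tert-butyldimethyl({2-[(2R,5S)-5-[(phenylsulfonyl)methyl]oxan-2-yl]prop-2-en-1-yl}oxy)silane F6.
- n-BuLi in THF at −78 °C would turn F6 into its α-lithio derivative F7, which would be alkylated by F5 to the coupled sulfone carrying the phenylsulfonyl group on C1' F8.
- Sodium amalgam (Na/Hg) with Na2HPO4 in MeOH/THF at −20 °C would remove the non-allylic sulfonyl group without touching the alkenes, giving 30.

Step 7. Facial discrimination in the hydride transfer may be incomplete if the alkenyl group and the CH2CH2 chain do not differ enough at the catalyst, or if the silyl ether oxygen perturbs binding. Uncatalysed conjugate reduction may also compete. The fallback sets out from 10 and comes back at 12, passing over 11. Sharpless kinetic resolution of racemic 10 (Ti(OiPr)4, L-(+)-diisopropyl tartrate, t-BuOOH (0.6 equiv), 4 Å MS, CH2Cl2, −20 °C) would epoxidise the (S)-enantiomer to (1S)-1-[(2R)-2-{[(tert-butyldimethylsilyl)oxy]methyl}oxiran-2-yl]-3-(oxetan-3-yl)propan-1-ol F9. The slow-reacting (R)-alcohol 12 would be recovered and separated by chromatography.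

Further compounds
F1 | step 8 | (3R)-2-{[(tert-butyldimethylsilyl)oxy]methyl}-5-(oxetan-3-yl)pent-1-en-3-yl acetate | C=C(CO[Si](C)(C)C(C)(C)C)[C@H](OC(C)=O)CCC1COC1
F2 | step 8 | (3R,6R)-7-bromo-2-{[(tert-butyldimethylsilyl)oxy]methyl}-6-[(trimethylsilyloxy)methyl]hept-1-en-3-yl acetate | C[Si](C)(C)OC[C@H](CBr)CC[C@@H](OC(C)=O)C(=C)CO[Si](C)(C)C(C)(C)C
F3 | step 8 | (2R,5R)-2-(bromomethyl)-6-{[(tert-butyldimethylsilyl)oxy]methyl}hept-6-ene-1,5-diol | OC[C@H](CBr)CC[C@@H](O)C(=C)CO[Si](C)(C)C(C)(C)C
F4 | step 18 | (2E,6R)-3,11-dimethyl-7-methylidene-6-[(triisopropylsilyl)oxy]dodeca-2,10-dien-1-ol | C=C(CCC=C(C)C)[C@H](O[Si](C(C)C)(C(C)C)C(C)C)CC/C(C)=C/CO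
F5 | step 18 | {[(2E,6R)-1-bromo-3,11-dimethyl-7-methylidenedodeca-2,10-dien-6-yl]oxy}triisopropylsilane | C=C(CCC=C(C)C)[C@H](O[Si](C(C)C)(C(C)C)C(C)C)CC/C(C)=C/CBr
F6 | step 18 | tert-butyldimethyl({2-[(2R,5S)-5-[(phenylsulfonyl)methyl]oxan-2-yl]prop-2-en-1-yl}oxy)silane | O=S(=O)(C[C@H]1CC[C@H](C(=C)CO[Si](C)(C)C(C)(C)C)OC1)c1ccccc1
F7 | step 18 | α-lithio derivative of F6 (lithium on the sulfonyl carbon) | [Li]C([C@H]1CC[C@H](C(=C)CO[Si](C)(C)C(C)(C)C)OC1)S(=O)(=O)c1ccccc1
F8 | step 18 | coupled sulfone carrying the phenylsulfonyl group on C1' (both epimers at that carbon) | C=C(CCC=C(C)C)[C@H](O[Si](C(C)C)(C(C)C)C(C)C)CC/C(C)=C/CC([C@H]1CC[C@H](C(=C)CO[Si](C)(C)C(C)(C)C)OC1)S(=O)(=O)c1ccccc1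
F9 | step 7 | (1S)-1-[(2R)-2-{[(tert-butyldimethylsilyl)oxy]methyl}oxiran-2-yl]-3-(oxetan-3-yl)propan-1-ol | C1O[C@]1(CO[Si](C)(C)C(C)(C)C)[C@@H](O)CCC2COC2
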